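A small charge of starting material meets a solid partner that must dissolve before it can react, and delta and beta differ in the loading of that solid and in the feed.

| flask | starting material | solid partner | remark | time |
|---|---|---|---|---|
| Sunday's | 0.10 M (fed, over 6.0 h) | 0.067 M | run made earlier |  |
| Friday's | 0.10 M (fed, over 6.0 h) | 0.19 M | run made earlier |  |
| delta | 0.10 M (fed, over 6.0 h) | 0.0800 M |  | 40 h |
| beta | 0.10 M | 0.300 M | everything together at the start | 40 h |

| run | time / h | target / % | over-reaction product / % |
|---|---|---|---|
| Sunday's | 2.50 | 0 | 0.1 |
| Sunday's | 3.00 | 0.1 | 0 |
| Sunday's | 5.00 | 0.7 | 0 |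
| Sunday's | 8.00 | 2.3 | 0 |
| Sunday's | 12.0 | 7.2 | 0.8 |
| Sunday's | 20.0 | 16.1 | 2.4 |
| Sunday's | 30.0 | 24.3 | 4.7 |
| Friday's | 2.50 | 0 | 0 |
| Friday's | 3.00 | 1.2 | 0.3 |
| Friday's | 5.00 | 0 | 0 |
| Friday's | 8.00 | 1.9 | 0.5 |
| Friday's | 12.0 | 6.2 | 0.7 |
| Friday's | 20.0 | 15.7 | 1.4 |
| Friday's | 30.0 | 25.0 | 5.2 |

(standard deviation of a reading: 0.5 percentage points)

- which one finishes higher in share of target in all that became target or over-reaction product ("neither" within 2 percentage points) (delta / beta / neither)
- share of target in all that became target or over-reaction product, delta
- share of target in all that became target or over-reaction product, beta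

- as a solid, counted per litre of solution: solid partner
- the analysis behind the earlier runs scatters by 0.5 percentage points, standard deviation
- at the start none of the solid partner is in solution
- percentages count the whole charge, also what has not yet gone in

Does the loading matter? Friday's run holds 2.84 times the solid of Sunday's, yet at 30.0 h the sum of target and over-reaction product reads 30.2% against 29.0%, a gap close to the scatter of the readings. So I take it that, while solid stands, dissolved c(solid partner) does not follow the loading and the solid drains at a steady, zero-order rate. Counting one partner per product, the rise of that sum from 20.0 h to 30.0 h gives a drain of 0.00118 M/h.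

How long does the solid last? The charge of solid over the drain is its running time, 67.8 h for delta, longer than the 40 h asked. For beta it is 254 h. So the loading does not part them.

Does the feed? I put delta behind beta by 3.00 h. The pooled share falls from 89.3% to 83.3% over those readings; carried whole to the end, that lag reckons at 1.8 percentage points, less than the margin of 2 points. I reckon neither.

The forecast says neither, with delta at 77% (72% to 82%) and beta at 75.5% (71% to 80%): “Extra solid gains nothing”.

The flask gives neither: delta 76.9%, beta 76.4%, a gap of 0.50 points, smaller than my 1.8 points.

    starting material → open intermediate (k = 0.286 /h)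
    fresh partner → second intermediate (k = 0.363 /h)
    open intermediate + second intermediate → target (k = 1.69 /M/h)
    2 second intermediate → homo product (k = 1.27 /M/h)
    target → over-reaction product (k = 0.0159 /h)
    solid partner ⇌ fresh partner, rate k6*(cs6 - [fresh partner]) while solid is left; crystals form when [fresh partner] > cs6 (solubility = 6.60 mM, k = 0.689 /h)

In delta the half-life of starting material, 2.4 h, lies far below that of target, 44 h. At 40.0 h open intermediate, the resting state, holds 58.4% and c(fresh partner) reads 0.00432 M. Delta's solid stands at 18.0% of its charge, so 0.0656 M is drawn, more than the 0.0472 M of my drain, and second intermediate, homo product and fresh partner hold partner too. The flask's drain at that time in delta, the rate constant of fresh partner to second intermediate times c(fresh partner), is 0.00157 M/h, which shortens delta's running time from 67.8 h to 51.0 h and beta's from 254 h to 191 h. In beta read at 144 h, solid stands at 23.7%, and the share is 26.7%.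

(Readings and results are calculated for an exercise; scatter was added.)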